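## The problem

The target 17 is a 2,5-diaryl-3,4-dimethyltetrahydrofuran: one five-membered ring (O1, C2–C5) in which every carbon is a stereocentre, with a 4-hydroxy-3-methoxyphenyl ring on C2 and a 3-hydroxy-4,5-dimethoxyphenyl ring on C5. The relative configuration is 2,3-trans, 3,4-cis, 4,5-trans, so the two aryl groups are cis to each other and the two methyl groups are cis to each other. With identical aryl rings the compound would be meso, so the (2S,3S,4R,5R) enantiomer is defined only by which end carries which ring, and the absolute configuration must be fixed when the first aryl-bearing carbon is made. The centres can relay information: C4 and C5 can be set together in one carbonyl addition, C4 can direct the C3 methyl, and C3 and C4 together can direct the approach to C2. The cis-dimethyl relation is the less stable one beside an enolisable carbonyl, so C3 has to be set kinetically and kept away from base afterwards. Both ring C–O bonds are benzylic to electron-rich arenes (acid ionises them, hydrogenolysis cleaves them), and the free para-hydroxyl on the C2 ring allows quinone-methide ring opening under base, so the phenols stay masked until a mild last step. The feature that makes the key step possible is that C2 is a single carbon between O1 and C3: it can enter as carbon monoxide once the C5 hydroxyl, C4 and an alkyne carbon at C3 are in place as a homopropargylic alcohol, the second alkyne carbon surviving as an exocyclic methylene that becomes the C3 methyl.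

## Retrosynthesis

Target 17 to bis(silyl ether) 16. The two phenolic O–H bonds are traced back to O–Si bonds. Silyl ethers are preferred to benzyl ethers, whose hydrogenolysis would compete with cleavage of the benzylic C2–O1 and C5–O1 bonds and which would not survive the alkene hydrogenation planned earlier. Compound 16 differs from 17 only by the protecting groups. The forward step must free both phenols without generating a phenoxide that could open the ring at C2.

Compound 16 to lactol acetate 11 and aryl bromide 13. The C2–aryl bond is cut. Acetate 11 serves as the precursor of a C2 oxocarbenium ion, and the aryl group arrives as arylzinc bromide 15, made through Grignard reagent 14 from bromide 13, the silyl ether of phenol 12. The neighbouring cut at C2–H (hydride delivery to a 2-aryl oxocarbenium ion) is rejected: a nucleophile enters anti to the two methyl groups, so hydride would leave the aryl group cis to the C3 methyl, whereas an aryl nucleophile gives the required 2,3-trans, 2,5-cis pattern. Acetate 11 has one aryl ring fewer and no defined C2 centre. The forward reaction must be face-selective and must outrun loss of the C3 proton from the cation.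

Acetate 11 to lactone 9. The C2–OAc group is traced back to the lactone carbonyl through aluminium lactolate 10, formed by hydride reduction and acetylated in the same flask. No skeletal simplification results, but C2 is now a carbonyl carbon, the oxidation level at which carbon monoxide delivers it. The forward step must stop at the lactol stage and leave C3 untouched.

Lactone 9 to α-methylene lactone 8. The two C–H bonds made by hydrogenation are removed. The alternative cut at C3–CH3 (enolate methylation of a C3-unsubstituted lactone) would place the new methyl trans to the C4 methyl, which is the wrong relation. Addition of hydrogen to the methylene group anti to the C4 methyl gives the cis-dimethyl lactone. Compound 8 has only the C4 and C5 stereocentres. The forward step needs facial control from C4 and no migration of the double bond into the ring.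

α-Methylene lactone 8 to homopropargylic alcohol 6 and carbon monoxide 7. The O1–C2 and C2–C3 bonds are cut together, removing the ring and the carbonyl carbon in one operation. Cutting O1–C5 instead (lactonisation of a hydroxy acrylate) would still require a separate construction of the acrylate. Alcohol 6 is acyclic, carries only the anti C4/C5 pair, and its terminal alkyne already holds C3 and the future methyl carbon. The forward reaction must close the five-membered exo-methylene lactone and not the six-membered endo isomer, and has no stereochemical duty.

Alcohol 6 to aldehyde 2 and mesylate 4. The C4–C5 bond is cut. Mesylate 4, from (S)-but-3-yn-2-ol 3, is converted into the chiral allenylzinc reagent 5, which adds to aldehyde 2, the silyl ether of the commercial phenol 1. This delivers the alkyne directly, whereas a crotylation or aldol construction of the same anti pair would need further steps to install it. The forward reaction must be anti-selective and must transfer the configuration of 3 to C4 with overall inversion (anti SN2' oxidative addition, then syn SE2' addition), which is why the (S) alcohol is chosen for the (4R,5R) series.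

## Roads not taken

Alternative 1: The ring is cut at O1–C2 and C4–C5. In the forward sense, Sn(OTf)2 catalyses a (3+2) annulation between the donor–acceptor cyclopropane A1 (aryl and methyl cis) and aldehyde A2 to give the tetrahydrofuran gem-diester A3. This is the most convergent of the four plans: both aryl rings arrive in one step, the 2,5-cis relation (set last in the chosen route) comes from the annulation itself, and inversion at the donor carbon turns the cis cyclopropane into the 2,3-trans ring. Its weak points are at C4 and at the substrate. The gem-diester must be cut down to one methyl group (decarboxylation, reduction, activation, deoxygenation), and the C4 configuration is then decided by protonation of an ester enolate that must end cis to one neighbour whichever face is taken. Cyclopropane A1 needs its own enantioselective synthesis, and its para-oxygenated donor ring favours ring opening and racemisation under the Lewis acid. The final debenzylation by hydrogenolysis competes with the two benzylic ring C–O bonds. Against the better convergence of this road, the chosen plan introduces C4 directly as a methyl-bearing stereocentre from a purchasable enantiopure alcohol and never has to adjust it.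

Alternative 2: The cuts are C2–C3 and O1–C5 (the lactone carbonyl becoming C5). In the forward sense, a chiral phosphoric acid catalyses addition of the ester-substituted crotylboronate A4 to aldehyde A5, and the resulting borate lactonises in situ to the α-methylene lactone A6. Because the target is pseudo-symmetric, A6 enters the same endgame as lactone 8 with the aryl roles exchanged. In step economy this road is better: one catalytic step replaces mesylation, propargylation and carbonylation, it starts from a cheaper aldehyde, and it needs neither carbon monoxide nor Et2Zn. Its weak points are in reactivity and control. Allylboronates carrying an ester on the central carbon are deactivated and normally call for strong acid or heat, and enantiofacial control by a phosphoric acid for this methyl-substituted, ester-bearing reagent is not established to the degree that it is for simple allyl and allenyl boronates. Reagent A4 must also be geometrically pure, and acid with the electron-rich benzylic borate risks ionisation at the new carbinol centre. The less available trioxygenated ring would then have to be made into the organozinc partner. Against the shorter sequence, the chosen plan offers an absolute configuration derived stereospecifically from an enantiopure reagent with a predictable sense, and a ring-forming step that needs only regiocontrol.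

Alternative 3: Both future methyl C–C bonds (at C3 and C4) are cut. In the forward sense, the thiocarbonyl ylide released from sulfide A8 with CsF adds across the C=C bond of the enantiopure butenolide A7, anti to the aryl group, to give the cis-fused thiolane A9. Desulfurisation with Raney nickel would then unveil both methyl groups as lactone A10, the benzyl counterpart of 9. In one respect this road is better than the chosen one: the cis-dimethyl relation is enforced by the ring fusion and does not depend on facial selectivity in a hydrogenation. Its weak points are that A7 has a γ-hydrogen that is both benzylic and vinylogously acidic, so it can racemise through the 2-oxyfuran under basic fluoride conditions. Raney nickel also threatens the benzylic C5–O1 bond and the benzyl ether. Making A7 as a single enantiomer costs as many steps as steps 1 to 4 here. Against the enforced cis relation, the chosen plan offers a configurationally robust intermediate (alcohol 6 has no acidic stereocentre) and a catalytic, atom-economical ring closure.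

Key step: step 4

Assumption: allenylzinc 5 is formulated as its ethylzinc species, and lactolate 10 and acetate 11 as mixtures of C2 epimers; neither point affects the outcome, because 5 reacts only through its allenyl group and C2 becomes planar in step 8.

## Route

Step 1
Reactants: 1 3-hydroxy-4,5-dimethoxybenzaldehyde
Product: 2 3-(tert-butyldimethylsilyloxy)-4,5-dimethoxybenzaldehyde
Conditions: TBSCl, imidazole, DMF, 23 °C
Reagents that add atoms: tert-butyldimethylsilyl chloride, CC(C)(C)[Si](C)(C)Cl
Why: Imidazole-promoted silylation of a phenol; the aryl silyl ether removes the acidic proton before the organozinc and hydride steps and is stable to hydrogenation.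

Step 2
Reactants: 3 (S)-but-3-yn-2-ol
Product: 4 (S)-but-3-yn-2-yl methanesulfonate
Conditions: MsCl, Et3N, CH2Cl2, −78 to 0 °C
Reagents that add atoms: methanesulfonyl chloride, CS(=O)(=O)Cl
Why: O-Sulfonylation of a secondary alcohol, which does not touch the stereocentre; the mesylate should be used without chromatography.

Step 3
Reactants: 2 3-(tert-butyldimethylsilyloxy)-4,5-dimethoxybenzaldehyde, 4 (S)-but-3-yn-2-yl methanesulfonate
Product: 6 (1R,2R)-1-[3-(tert-butyldimethylsilyloxy)-4,5-dimethoxyphenyl]-2-methylbut-3-yn-1-ol, via allenylzinc reagent 5 (not isolated)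
Conditions: Pd(OAc)2 (5 mol%), PPh3 (5 mol%), Et2Zn (3 equiv), THF, −78 to −20 °C
Reagents that add atoms: none
Why: Marshall propargylation: zerovalent palladium opens mesylate 4 in an anti SN2' sense, transmetallation with Et2Zn gives the configurationally defined allenylzinc 5, and its syn SE2' addition to aldehyde 2 through a cyclic transition state forms the C4–C5 bond. The methyl-bearing centre is set by chirality transfer from 4 with overall inversion (S mesylate to 2R), and the carbinol centre is set anti to it (1R) by the cyclic transition state in which the aryl group avoids the allenyl methyl.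

Step 4
Reactants: 6 (1R,2R)-1-[3-(tert-butyldimethylsilyloxy)-4,5-dimethoxyphenyl]-2-methylbut-3-yn-1-ol, 7 carbon monoxide
Product: 8 (4R,5R)-5-[3-(tert-butyldimethylsilyloxy)-4,5-dimethoxyphenyl]-4-methyl-3-methylidenedihydrofuran-2(3H)-one
Conditions: PdCl2 (10 mol%), thiourea (10 mol%), CO (3 atm), acetone, 50 °C
Reagents that add atoms: none
Why: Thiourea-ligated divalent palladium takes up the C5 hydroxyl and CO to give an alkoxycarbonyl–palladium species (O1–C2), which adds syn across the tethered terminal alkyne so that C2 bonds to the internal alkyne carbon C3; protonolysis of the vinyl–palladium bond by the HCl released at the outset frees 8 and returns PdCl2, so no oxidant is needed. The closest known reaction type is the palladium-catalysed cyclocarbonylation of but-3-yn-1-ols to α-methylene-γ-butyrolactones. The one ring is closed by a 5-exo-dig acylpalladation, the terminal alkyne carbon ending as the exocyclic methylene. No stereocentre is created: C4 and C5 arrive from 6, take no part in bond making, and the neutral medium offers no path for epimerising the propargylic C4–H. The step needs regioselectivity for the five-membered exo-methylene lactone over the six-membered endo isomer, which the short tether between the palladium-bound carbonyl and C3 secures, and chemoselectivity over intermolecular alkoxycarbonylation, which intramolecular delivery in a solvent free of other alcohols secures. The anti configuration of 6 places aryl and methyl trans on the new ring, so closure meets no added strain.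

Step 5
Reactants: 8 (4R,5R)-5-[3-(tert-butyldimethylsilyloxy)-4,5-dimethoxyphenyl]-4-methyl-3-methylidenedihydrofuran-2(3H)-one
Product: 9 (3S,4R,5R)-5-[3-(tert-butyldimethylsilyloxy)-4,5-dimethoxyphenyl]-3,4-dimethyldihydrofuran-2(3H)-one
Conditions: H2 (1 atm), 5% Pd/C, EtOAc, 23 °C
Reagents that add atoms: none
Why: Heterogeneous syn hydrogenation of a 1,1-disubstituted alkene; hydrogen should reach C3 on the face that carries the C4 hydrogen, anti to the adjacent methyl group, so the new methyl ends cis to the C4 methyl (3S), the usual outcome for β-substituted α-methylene-γ-butyrolactones. Neutral EtOAc at 1 atm should spare the aryl silyl ether and the benzylic C5–O bond.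

Step 6
Reactants: 9 (3S,4R,5R)-5-[3-(tert-butyldimethylsilyloxy)-4,5-dimethoxyphenyl]-3,4-dimethyldihydrofuran-2(3H)-one
Product: 11 (3S,4R,5R)-5-[3-(tert-butyldimethylsilyloxy)-4,5-dimethoxyphenyl]-3,4-dimethyltetrahydrofuran-2-yl acetate (C2 epimers), via diisobutylaluminium lactolate 10 (not isolated)
Conditions: i-Bu2AlH, CH2Cl2, −78 °C; then pyridine, DMAP, Ac2O, −78 to −20 °C
Reagents that add atoms: acetic anhydride, CC(=O)OC(C)=O
Why: One-pot reductive acetylation of a lactone: at −78 °C the reduction stops at the tetrahedral aluminium lactolate 10, which is acylated in the same flask, so no free lactol or enolisable carbonyl is exposed to base and C3 is preserved. The C2 configuration is irrelevant because it is erased in step 8.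

Step 7
Reactants: 12 4-bromo-2-methoxyphenol
Product: 13 (4-bromo-2-methoxyphenoxy)(tert-butyl)dimethylsilane
Conditions: TBSCl, imidazole, DMF, 23 °C
Reagents that add atoms: tert-butyldimethylsilyl chloride, CC(C)(C)[Si](C)(C)Cl
Why: Imidazole-promoted silylation of a phenol, giving an aryl bromide that tolerates magnesium insertion.

Step 8
Reactants: 11 (3S,4R,5R)-5-[3-(tert-butyldimethylsilyloxy)-4,5-dimethoxyphenyl]-3,4-dimethyltetrahydrofuran-2-yl acetate, 13 (4-bromo-2-methoxyphenoxy)(tert-butyl)dimethylsilane
Product: 16 (2S,3S,4R,5R)-2-[4-(tert-butyldimethylsilyloxy)-3-methoxyphenyl]-5-[3-(tert-butyldimethylsilyloxy)-4,5-dimethoxyphenyl]-3,4-dimethyltetrahydrofuran, via arylmagnesium bromide 14 (not isolated), via arylzinc bromide 15 (not isolated)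
Conditions: 13, Mg, THF, 50 °C; ZnBr2, 0 °C; then 11, BF3·OEt2, CH2Cl2, −78 to 0 °C
Reagents that add atoms: none
Why: BF3·OEt2 ionises acetate 11 to the cyclic oxocarbenium ion, which arylzinc 15 (from Grignard reagent 14 by transmetallation) captures in a Lewis acid-promoted substitution of a 2-acyloxy cyclic ether by an organozinc reagent. In the envelope that keeps the C4 methyl and the C5 aryl pseudo-equatorial, inside attack occurs on the face opposite both methyl groups, which should give the 2,3-trans (2S) product with the two aryl groups cis.

Step 9
Reactants: 16 (2S,3S,4R,5R)-2-[4-(tert-butyldimethylsilyloxy)-3-methoxyphenyl]-5-[3-(tert-butyldimethylsilyloxy)-4,5-dimethoxyphenyl]-3,4-dimethyltetrahydrofuran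
Product: 17 (2S,3S,4R,5R)-2-(4-hydroxy-3-methoxyphenyl)-5-(3-hydroxy-4,5-dimethoxyphenyl)-3,4-dimethyltetrahydrofuran
Conditions: Bu4NF, AcOH, THF, 0 to 23 °C
Reagents that add atoms: none
Why: Fluoride-mediated cleavage of both aryl silyl ethers, driven by Si–F bond formation; the AcOH buffer protonates each phenoxide as it forms, so the para-hydroxybenzylic ether at C2 should not open through a quinone methide.

## Compound list

1 | 3-hydroxy-4,5-dimethoxybenzaldehyde | COc1cc(C=O)cc(O)c1OC | starting material
2 | 3-(tert-butyldimethylsilyloxy)-4,5-dimethoxybenzaldehyde | COc1cc(C=O)cc(O[Si](C)(C)C(C)(C)C)c1OC | intermediate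
3 | (S)-but-3-yn-2-ol | C#C[C@H](C)O | starting material
4 | (S)-but-3-yn-2-yl methanesulfonate | C#C[C@H](C)OS(C)(=O)=O | intermediate
5 | ethyl[(M)-buta-1,2-dien-1-yl]zinc (allenylzinc reagent, not isolated) | CC([H])=[C@]=C([H])[Zn]CC | intermediate
6 | (1R,2R)-1-[3-(tert-butyldimethylsilyloxy)-4,5-dimethoxyphenyl]-2-methylbut-3-yn-1-ol | C#C[C@@H](C)[C@@H](O)c1cc(O[Si](C)(C)C(C)(C)C)c(OC)c(OC)c1 | intermediate
7 | carbon monoxide | [C-]#[O+] | starting material
8 | (4R,5R)-5-[3-(tert-butyldimethylsilyloxy)-4,5-dimethoxyphenyl]-4-methyl-3-methylidenedihydrofuran-2(3H)-one | C=C1C(=O)O[C@@H](c2cc(O[Si](C)(C)C(C)(C)C)c(OC)c(OC)c2)[C@@H]1C | intermediate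
9 | (3S,4R,5R)-5-[3-(tert-butyldimethylsilyloxy)-4,5-dimethoxyphenyl]-3,4-dimethyldihydrofuran-2(3H)-one | O=C1O[C@@H](c2cc(O[Si](C)(C)C(C)(C)C)c(OC)c(OC)c2)[C@H](C)[C@@H]1C | intermediate
10 | diisobutyl{[(3S,4R,5R)-5-[3-(tert-butyldimethylsilyloxy)-4,5-dimethoxyphenyl]-3,4-dimethyltetrahydrofuran-2-yl]oxy}aluminium (C2 epimers, not isolated) | CC(C)C[Al](CC(C)C)OC1O[C@@H](c2cc(O[Si](C)(C)C(C)(C)C)c(OC)c(OC)c2)[C@H](C)[C@@H]1C | intermediate
11 | (3S,4R,5R)-5-[3-(tert-butyldimethylsilyloxy)-4,5-dimethoxyphenyl]-3,4-dimethyltetrahydrofuran-2-yl acetate (C2 epimers) | CC(=O)OC1O[C@@H](c2cc(O[Si](C)(C)C(C)(C)C)c(OC)c(OC)c2)[C@H](C)[C@@H]1C | intermediate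
12 | 4-bromo-2-methoxyphenol | COc1cc(Br)ccc1O | starting material
13 | (4-bromo-2-methoxyphenoxy)(tert-butyl)dimethylsilane | COc1cc(Br)ccc1O[Si](C)(C)C(C)(C)C | intermediate
14 | [4-(tert-butyldimethylsilyloxy)-3-methoxyphenyl]magnesium bromide (not isolated) | COc1cc([Mg]Br)ccc1O[Si](C)(C)C(C)(C)C | intermediate
15 | [4-(tert-butyldimethylsilyloxy)-3-methoxyphenyl]zinc bromide (not isolated) | COc1cc([Zn]Br)ccc1O[Si](C)(C)C(C)(C)C | intermediate
16 | (2S,3S,4R,5R)-2-[4-(tert-butyldimethylsilyloxy)-3-methoxyphenyl]-5-[3-(tert-butyldimethylsilyloxy)-4,5-dimethoxyphenyl]-3,4-dimethyltetrahydrofuran | COc1cc([C@H]2O[C@@H](c3cc(O[Si](C)(C)C(C)(C)C)c(OC)c(OC)c3)[C@H](C)[C@@H]2C)ccc1O[Si](C)(C)C(C)(C)C | intermediate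
17 | (2S,3S,4R,5R)-2-(4-hydroxy-3-methoxyphenyl)-5-(3-hydroxy-4,5-dimethoxyphenyl)-3,4-dimethyltetrahydrofuran | COc1cc([C@H]2O[C@@H](c3cc(O)c(OC)c(OC)c3)[C@H](C)[C@@H]2C)ccc1O | target

## Step count and risks

Total step count: 9. Longest linear sequence: 7 steps (steps 1, 3, 4, 5, 6, 8, 9); steps 2 and 7 prepare the two side components.

Step 4 (key step). The likeliest failures are reduction of divalent palladium to the metal by CO before the alkoxycarbonyl species turns over, slow alkoxycarbonyl formation at a hindered secondary benzylic alcohol, and acid-promoted ionisation of the electron-rich benzylic C–O bond by the HCl carried in the cycle. Fallback, from 6 back to 8, builds the same lactone without CO, C2 then coming from the terminal alkyne carbon. Hydroboration of the alkyne with Cy2BH and oxidation with NaBO3 gives the lactol (4R,5R)-5-[3-(tert-butyldimethylsilyloxy)-4,5-dimethoxyphenyl]-4-methyltetrahydrofuran-2-ol F2. Oxidation with TEMPO/PhI(OAc)2 gives the lactone (4R,5R)-5-[3-(tert-butyldimethylsilyloxy)-4,5-dimethoxyphenyl]-4-methyldihydrofuran-2(3H)-one F3. Enolisation with LiN(i-Pr)2 and trapping with dimethyl(methylidene)ammonium iodide gives the Mannich base 3-[(dimethylamino)methyl] lactone F4. Quaternisation with MeI gives the trimethylammonium iodide F5, and elimination with NaHCO3 returns the route at 8.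

Step 3. The anti:syn ratio may erode, because conjugated electron-rich aldehydes react through a looser transition state. The allenylpalladium intermediate may also partly racemise before transmetallation, lowering the enantiomeric purity of C4. Fallback, from 2 back to 6: a chiral phosphoric acid-catalysed allenylboration of 2 with an excess of racemic 2-(buta-1,2-dien-1-yl)-4,4,5,5-tetramethyl-1,3,2-dioxaborolane (kinetic resolution of the reagent, anti-selective through a closed six-membered transition state). The (R)-configured 3,3'-bis(2,4,6-triisopropylphenyl)-BINOL phosphoric acid is expected to give the (1R) carbinol, by analogy with allyl- and allenylborations of aryl aldehydes; the antipodal acid would be used if the sense proved opposite. The first-formed borate ester 2-{[(1R,2R)-1-[3-(tert-butyldimethylsilyloxy)-4,5-dimethoxyphenyl]-2-methylbut-3-yn-1-yl]oxy}-4,4,5,5-tetramethyl-1,3,2-dioxaborolane F1 is hydrolysed on work-up to 6.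

Step 5. Palladium hydride may move the double bond into the ring, giving a tetrasubstituted butenolide that resists reduction or reduces from the wrong face. Facial selectivity may also be incomplete, since the C5 aryl group lies on the face that must accept hydrogen, and prolonged exposure may hydrogenolyse the benzylic C5–O bond. Fallback, from 8 back to 9: conjugate reduction with LiBH(s-Bu)3 in THF at −78 °C gives the lithium enolate lithium (4R,5R)-5-[3-(tert-butyldimethylsilyloxy)-4,5-dimethoxyphenyl]-3,4-dimethyl-4,5-dihydrofuran-2-olate F6. Kinetic protonation at −78 °C (aq. NH4Cl) on the face anti to the C4 methyl gives the cis-dimethyl lactone 9 without a metal surface.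

Step 8. The oxocarbenium ion may lose the C3 proton to give an enol ether faster than the arylzinc adds, which would scramble C3 on reprotonation. Attack may also occur in part on the face syn to the methyl groups, and BF3·OEt2 may strip an aryl silyl ether. Fallback, from 9 back to 16, reverses the order of bond formation. Reduction with i-Bu2AlH at −78 °C and aqueous work-up gives the lactol (3S,4R,5R)-5-[3-(tert-butyldimethylsilyloxy)-4,5-dimethoxyphenyl]-3,4-dimethyltetrahydrofuran-2-ol F7. Addition of excess Grignard reagent 14 to its open hydroxy-aldehyde form gives the diol (1R,2R,3S)-1-[3-(tert-butyldimethylsilyloxy)-4,5-dimethoxyphenyl]-4-[4-(tert-butyldimethylsilyloxy)-3-methoxyphenyl]-2,3-dimethylbutane-1,4-diol F8 as a mixture at C4 of the chain. Treatment with MsCl and Et3N then sulfonylates and ionises the more electron-rich para-silyloxybenzylic position, and the C5 hydroxyl closes the ring to the favoured 2,3-trans isomer 16 with C5 retained.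

## Further compounds

F1 | step 3 | 2-{[(1R,2R)-1-[3-(tert-butyldimethylsilyloxy)-4,5-dimethoxyphenyl]-2-methylbut-3-yn-1-yl]oxy}-4,4,5,5-tetramethyl-1,3,2-dioxaborolane | C#C[C@@H](C)[C@@H](OB1OC(C)(C)C(C)(C)O1)c1cc(O[Si](C)(C)C(C)(C)C)c(OC)c(OC)c1
F2 | step 4 | (4R,5R)-5-[3-(tert-butyldimethylsilyloxy)-4,5-dimethoxyphenyl]-4-methyltetrahydrofuran-2-ol (C2 epimers) | C1C(O)O[C@@H](c2cc(O[Si](C)(C)C(C)(C)C)c(OC)c(OC)c2)[C@@H]1C
F3 | step 4 | (4R,5R)-5-[3-(tert-butyldimethylsilyloxy)-4,5-dimethoxyphenyl]-4-methyldihydrofuran-2(3H)-one | C1C(=O)O[C@@H](c2cc(O[Si](C)(C)C(C)(C)C)c(OC)c(OC)c2)[C@@H]1C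
F4 | step 4 | (4R,5R)-5-[3-(tert-butyldimethylsilyloxy)-4,5-dimethoxyphenyl]-3-[(dimethylamino)methyl]-4-methyldihydrofuran-2(3H)-one (C3 epimers) | CN(C)CC1C(=O)O[C@@H](c2cc(O[Si](C)(C)C(C)(C)C)c(OC)c(OC)c2)[C@@H]1C
F5 | step 4 | {(4R,5R)-5-[3-(tert-butyldimethylsilyloxy)-4,5-dimethoxyphenyl]-4-methyl-2-oxotetrahydrofuran-3-yl}methyl(trimethyl)ammonium iodide | C[N+](C)(C)CC1C(=O)O[C@@H](c2cc(O[Si](C)(C)C(C)(C)C)c(OC)c(OC)c2)[C@@H]1C.[I-]
F6 | step 5 | lithium (4R,5R)-5-[3-(tert-butyldimethylsilyloxy)-4,5-dimethoxyphenyl]-3,4-dimethyl-4,5-dihydrofuran-2-olate | [Li+].CC1=C([O-])O[C@@H](c2cc(O[Si](C)(C)C(C)(C)C)c(OC)c(OC)c2)[C@@H]1C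
F7 | step 8 | (3S,4R,5R)-5-[3-(tert-butyldimethylsilyloxy)-4,5-dimethoxyphenyl]-3,4-dimethyltetrahydrofuran-2-ol (C2 epimers) | OC1O[C@@H](c2cc(O[Si](C)(C)C(C)(C)C)c(OC)c(OC)c2)[C@H](C)[C@@H]1C
F8 | step 8 | (1R,2R,3S)-1-[3-(tert-butyldimethylsilyloxy)-4,5-dimethoxyphenyl]-4-[4-(tert-butyldimethylsilyloxy)-3-methoxyphenyl]-2,3-dimethylbutane-1,4-diol (C4 epimers) | COc1cc(cc(O[Si](C)(C)C(C)(C)C)c1OC)[C@H](O)[C@H](C)[C@H](C)C(O)c1ccc(O[Si](C)(C)C(C)(C)C)c(OC)c1
A1 | alternative 1 | dimethyl (2R,3R)-2-[4-(benzyloxy)-3-methoxyphenyl]-3-methylcyclopropane-1,1-dicarboxylate (aryl and methyl cis) | COC(=O)C1(C(=O)OC)[C@H](C)[C@@H]1c1ccc(OCc2ccccc2)c(OC)c1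
A2 | alternative 1 | 3-(benzyloxy)-4,5-dimethoxybenzaldehyde | COc1cc(C=O)cc(OCc2ccccc2)c1OC
A3 | alternative 1 | dimethyl 5-[4-(benzyloxy)-3-methoxyphenyl]-2-[3-(benzyloxy)-4,5-dimethoxyphenyl]-4-methyltetrahydrofuran-3,3-dicarboxylate (2,5-cis diaryl, methyl trans to the adjacent aryl, configuration as in 17) | COc1cc([C@H]2O[C@@H](c3cc(OCc4ccccc4)c(OC)c(OC)c3)C(C(=O)OC)(C(=O)OC)[C@@H]2C)ccc1OCc1ccccc1
A4 | alternative 2 | methyl (Z)-2-[(4,4,5,5-tetramethyl-1,3,2-dioxaborolan-2-yl)methyl]but-2-enoate | C/C=C(/CB1OC(C)(C)C(C)(C)O1)C(=O)OC
A5 | alternative 2 | 4-(tert-butyldimethylsilyloxy)-3-methoxybenzaldehyde | COc1cc(C=O)ccc1O[Si](C)(C)C(C)(C)C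
A6 | alternative 2 | (4S,5S)-5-[4-(tert-butyldimethylsilyloxy)-3-methoxyphenyl]-4-methyl-3-methylidenedihydrofuran-2(3H)-one | C=C1C(=O)O[C@H](c2ccc(O[Si](C)(C)C(C)(C)C)c(OC)c2)[C@H]1C
A7 | alternative 3 | (R)-5-[3-(benzyloxy)-4,5-dimethoxyphenyl]furan-2(5H)-one | O=C1C=C[C@H](c2cc(OCc3ccccc3)c(OC)c(OC)c2)O1
A8 | alternative 3 | chloromethyl (trimethylsilyl)methyl sulfide | C[Si](C)(C)CSCCl
A9 | alternative 3 | cis-fused 3-[3-(benzyloxy)-4,5-dimethoxyphenyl]tetrahydro-1H-thieno[3,4-c]furan-1-one, aryl on the exo face | O=C1O[C@@H](c3cc(OCc4ccccc4)c(OC)c(OC)c3)[C@@H]2CSC[C@H]12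
A10 | alternative 3 | (3S,4R,5R)-5-[3-(benzyloxy)-4,5-dimethoxyphenyl]-3,4-dimethyldihydrofuran-2(3H)-one | O=C1O[C@@H](c2cc(OCc3ccccc3)c(OC)c(OC)c2)[C@H](C)[C@@H]1C
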